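**Retrosynthetic overview**
- The only ring is the oxolane-2,5-dione. Its CH2–CH edge carries one C=O on each carbon, and both C=O are bound to the same ring oxygen; taking out the two CO units leaves a terminal oxirane (O bridging that CH2–CH pair).
- Both acyl–carbon bonds (CH2–C(=O) and CH–C(=O)) are therefore made in one pot by double carbonylation of a threo (R,R) epoxy silyl ether. The ring grows oxirane → oxetan-2-one → oxolane-2,5-dione, and the ring CH is set by SN2 inversion of the epoxide CH.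
- The threo epoxy alcohol comes from C2-symmetric (2R,2'R)-2,2'-bioxirane (D-threitol pool) by mono-opening with a propargyl ether acetylide.
- The (E)-trisubstituted alkene comes from hydroxyl-directed trans-hydrostannation of the propargylic alcohol, iododestannylation and B-alkyl Suzuki–Miyaura coupling with a homofarnesyl borane made from farnesol.
- Endgame: removal of both silyl ethers, then selective oxidation of the primary allylic alcohol to the enal.

Key step: step 11

Assumption: the ion-pair catalyst [(ClTPP)Al(THF)2][Co(CO)4] (ClTPP = meso-tetrakis(4-chlorophenyl)porphyrinato) is made beforehand from (ClTPP)AlCl and NaCo(CO)4 and is not counted as a step.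

**Route**

Step 1
Reactants: 1 (2R,3R)-2,3-dihydroxybutane-1,4-diyl bis(4-methylbenzenesulfonate) (1,4-di-O-tosyl-D-threitol)
Product: 2 (2R,2'R)-2,2'-bioxirane
Conditions: KOH, Et2O/H2O, 0 °C to rt
Reagents that add atoms: none
Why: Twofold intramolecular Williamson etherification (3-exo-tet) of the secondary alkoxides onto the primary tosylates should close both oxiranes without touching either stereocentre, so the (2R,3R) configuration is carried over unchanged.

Step 2
Reactants: 2 (2R,2'R)-2,2'-bioxirane; 3 1-methoxy-4-[(prop-2-yn-1-yloxy)methyl]benzene (4-methoxybenzyl propargyl ether)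
Product: 5 (1R)-5-[(4-methoxybenzyl)oxy]-1-[(2R)-oxiran-2-yl]pent-3-yn-1-ol, via lithium acetylide 4 (not isolated)
Conditions: 3, n-BuLi, THF, −78 °C; BF3·OEt2; then 2 (1.5 equiv), −78 °C; H2O
Reagents that add atoms: none
Why: BF3-promoted alkynylation of an epoxide should open one oxirane of the C2-symmetric bis-epoxide by SN2 at its CH2 terminus, the excess of 2 and the borate formed next to the second oxirane should hold the reaction at mono-opening, and since no stereocentre is touched the threo (R,R) epoxy alcohol results directly.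

Step 3
Reactants: 5 (1R)-5-[(4-methoxybenzyl)oxy]-1-[(2R)-oxiran-2-yl]pent-3-yn-1-ol
Product: 6 triethyl({(1R)-5-[(4-methoxybenzyl)oxy]-1-[(2R)-oxiran-2-yl]pent-3-yn-1-yl}oxy)silane
Conditions: TESCl, imidazole, CH2Cl2, 0 °C
Reagents that add atoms: chlorotriethylsilane, CC[Si](Cl)(CC)CC
Why: Imidazole-mediated silylation of a secondary alcohol is routine and also blocks Payne rearrangement of the epoxy alcohol in the later basic steps.

Step 4
Reactants: 6 triethyl({(1R)-5-[(4-methoxybenzyl)oxy]-1-[(2R)-oxiran-2-yl]pent-3-yn-1-yl}oxy)silane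
Product: 7 (5R)-5-[(2R)-oxiran-2-yl]-5-[(triethylsilyl)oxy]pent-2-yn-1-ol
Conditions: DDQ, CH2Cl2/pH 7 buffer, 0 °C
Reagents that add atoms: none
Why: Oxidative cleavage of the 4-methoxybenzyl ether by DDQ (hydride abstraction, then hydrolysis of the oxocarbenium ion) under buffered conditions should leave the silyl ether, the alkyne and the epoxide intact.

Step 5
Reactants: 7 (5R)-5-[(2R)-oxiran-2-yl]-5-[(triethylsilyl)oxy]pent-2-yn-1-ol
Product: 8 (2Z,5R)-5-[(2R)-oxiran-2-yl]-2-(tributylstannyl)-5-[(triethylsilyl)oxy]pent-2-en-1-ol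
Conditions: Bu3SnH (slow addition), [Cp*RuCl]4 (cat.), CH2Cl2, rt
Reagents that add atoms: tributyltin hydride, CCCC[SnH](CCCC)CCCC
Why: In the hydroxyl-directed ruthenium-catalysed trans-hydrostannation of a propargylic alcohol, hydrogen bonding of the free OH to the chloride ligand should place tin on the proximal alkyne carbon and hydrogen anti to it, which sets the geometry (H cis to CH2OH) that becomes the (E)-enal of the target.

Step 6
Reactants: 8 (2Z,5R)-5-[(2R)-oxiran-2-yl]-2-(tributylstannyl)-5-[(triethylsilyl)oxy]pent-2-en-1-ol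
Product: 9 (2Z,5R)-2-iodo-5-[(2R)-oxiran-2-yl]-5-[(triethylsilyl)oxy]pent-2-en-1-ol
Conditions: I2, CH2Cl2, 0 °C
Reagents that add atoms: iodine, [I][I]
Why: Iododestannylation is an electrophilic ipso-substitution at sp2 carbon and should replace tin by iodine with retention of the alkene geometry.

Step 7
Reactants: 10 (2E,6E)-3,7,11-trimethyldodeca-2,6,10-trien-1-ol ((2E,6E)-farnesol)
Product: 11 (2E,6E)-3,7,11-trimethyldodeca-2,6,10-trienal ((2E,6E)-farnesal)
Conditions: TEMPO (cat.), PhI(OAc)2, CH2Cl2, rt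
Reagents that add atoms: none
Why: Oxoammonium-mediated (TEMPO/PhI(OAc)2) oxidation of a primary allylic alcohol should give the enal without E/Z isomerisation of the conjugated alkene.

Step 8
Reactants: 11 (2E,6E)-3,7,11-trimethyldodeca-2,6,10-trienal
Product: 12 (3E,7E)-4,8,12-trimethyltrideca-1,3,7,11-tetraene
Conditions: Ph3PCH3Br, KOtBu, THF, 0 °C; then 11
Reagents that add atoms: methyltriphenylphosphonium bromide, [Br-].C[P+](c1ccccc1)(c1ccccc1)c1ccccc1
Why: Wittig methylenation of the enal with the non-stabilised ylide should give the terminal 1,3-diene without disturbing the trisubstituted alkenes.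

Step 9
Reactants: 9 (2Z,5R)-2-iodo-5-[(2R)-oxiran-2-yl]-5-[(triethylsilyl)oxy]pent-2-en-1-ol; 12 (3E,7E)-4,8,12-trimethyltrideca-1,3,7,11-tetraene
Product: 14 (2E,5E,9E)-6,10,14-trimethyl-2-{(2R)-2-[(2R)-oxiran-2-yl]-2-[(triethylsilyl)oxy]ethylidene}pentadeca-5,9,13-trien-1-ol, via B-homofarnesyl-9-BBN 13 (not isolated)
Conditions: 12, 9-BBN, THF, 0 °C to rt; then 9, Pd(dppf)Cl2·CH2Cl2 (cat.), AsPh3, Cs2CO3, DMF/H2O, rt
Reagents that add atoms: none
Why: 9-BBN should hydroborate only the monosubstituted terminal alkene of the diene (anti-Markovnikov) to give the homoallylic borane, and the B-alkyl Suzuki–Miyaura coupling proceeds with retention at sp2 carbon, so the homofarnesyl chain ends up cis to the CH2CH(OSiEt3) branch.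

Step 10
Reactants: 14 (2E,5E,9E)-6,10,14-trimethyl-2-{(2R)-2-[(2R)-oxiran-2-yl]-2-[(triethylsilyl)oxy]ethylidene}pentadeca-5,9,13-trien-1-ol
Product: 15 (2R)-2-[(1R,3E,7E,11E)-8,12,16-trimethyl-1-[(triethylsilyl)oxy]-4-{[(triethylsilyl)oxy]methyl}heptadeca-3,7,11,15-tetraen-1-yl]oxirane
Conditions: TESCl, imidazole, CH2Cl2, 0 °C
Reagents that add atoms: chlorotriethylsilane, CC[Si](Cl)(CC)CC
Why: Routine silylation of the primary allylic alcohol leaves no free hydroxyl in the carbonylation substrate.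

Step 11
Reactants: 15 (2R)-2-[(1R,3E,7E,11E)-8,12,16-trimethyl-1-[(triethylsilyl)oxy]-4-{[(triethylsilyl)oxy]methyl}heptadeca-3,7,11,15-tetraen-1-yl]oxirane
Product: 17 (3S)-3-[(1R,3E,7E,11E)-8,12,16-trimethyl-1-[(triethylsilyl)oxy]-4-{[(triethylsilyl)oxy]methyl}heptadeca-3,7,11,15-tetraen-1-yl]oxolane-2,5-dione, via beta-lactone 16 (not isolated)
Conditions: [(ClTPP)Al(THF)2][Co(CO)4] (5 mol%), CO (60 bar), 1,4-dioxane, 90 °C
Reagents that add atoms: carbon monoxide, [C-]#[O+]
Why: The aluminium porphyrin cation activates the epoxide, Co(CO)4− opens it by SN2 attack at the unsubstituted CH2, CO inserts into the C–Co bond and the aluminium alkoxide closes on the acyl cobalt to give beta-lactone 16 (4-exo-trig acyl substitution, epoxide CH retained); the same ion pair then activates the lactone, cobaltate attacks its alkyl C–O carbon with inversion, CO inserts again and the carboxylate closes on the new acyl cobalt to give the five-membered anhydride (5-exo-trig acyl substitution). The closest known reaction is the bimetallic Lewis acid/cobaltate double carbonylation of terminal epoxides to succinic anhydrides, a ring expansion 3 → 4 → 5 in which the epoxide oxygen becomes the anhydride oxygen. The only new stereocentre, the ring CH, is controlled by the (R)-epoxide carbon through the stereospecific SN2 inversion of the second insertion, while the neighbouring (R)-silyloxy centre is not touched, so the threo (R,R) epoxide should give the (S)-ring CH/(R)-carbinol pair of the target. The step needs regioselective first attack at CH2 (secured by the monosubstituted epoxide), inertness of the four trisubstituted alkenes (no hydride source is present and cobaltate does not add to unactivated alkenes) and silent oxygens (both hydroxyls are silyl ethers, so neither translactonisation to a γ-lactone nor alcoholysis of the anhydride can occur). Dioxane is chosen because it donates enough for the epoxide stage without blocking the Lewis acid in the lactone stage.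

Step 12
Reactants: 17 (3S)-3-[(1R,3E,7E,11E)-8,12,16-trimethyl-1-[(triethylsilyl)oxy]-4-{[(triethylsilyl)oxy]methyl}heptadeca-3,7,11,15-tetraen-1-yl]oxolane-2,5-dione
Product: 18 (3S)-3-[(1R,3E,7E,11E)-1-hydroxy-4-(hydroxymethyl)-8,12,16-trimethylheptadeca-3,7,11,15-tetraen-1-yl]oxolane-2,5-dione
Conditions: HF·pyridine, THF, 0 °C
Reagents that add atoms: none
Why: Fluoride-driven cleavage of both triethylsilyl ethers under acidic, water-free and alcohol-free conditions is chosen because the anhydride would not survive basic fluoride, aqueous acid or alcoholic solvents, and no stereocentre is touched.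

Step 13
Reactants: 18 (3S)-3-[(1R,3E,7E,11E)-1-hydroxy-4-(hydroxymethyl)-8,12,16-trimethylheptadeca-3,7,11,15-tetraen-1-yl]oxolane-2,5-dione
Product: 19 (3S)-3-[(1R,3E,7E,11E)-4-formyl-1-hydroxy-8,12,16-trimethylheptadeca-3,7,11,15-tetraen-1-yl]oxolane-2,5-dione
Conditions: TEMPO (cat.), PhI(OAc)2, CH2Cl2, rt
Reagents that add atoms: none
Why: TEMPO/PhI(OAc)2 oxidation is selective for a primary (here also allylic) alcohol over a secondary one and runs under non-basic anhydrous conditions in which the anhydride, the free secondary hydroxyl and the ring stereocentre should persist.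

**Compound list**

1 | (2R,3R)-2,3-dihydroxybutane-1,4-diyl bis(4-methylbenzenesulfonate) | Cc1ccc(cc1)S(=O)(=O)OC[C@@H](O)[C@H](O)COS(=O)(=O)c1ccc(C)cc1 | starting material
2 | (2R,2'R)-2,2'-bioxirane | C1O[C@H]1[C@H]1CO1 | intermediate
3 | 1-methoxy-4-[(prop-2-yn-1-yloxy)methyl]benzene | C#CCOCc1ccc(OC)cc1 | starting material
4 | lithium acetylide of 3 | [Li]C#CCOCc1ccc(OC)cc1 | intermediate
5 | (1R)-5-[(4-methoxybenzyl)oxy]-1-[(2R)-oxiran-2-yl]pent-3-yn-1-ol | COc1ccc(COCC#CC[C@@H](O)[C@H]2CO2)cc1 | intermediate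
6 | triethyl({(1R)-5-[(4-methoxybenzyl)oxy]-1-[(2R)-oxiran-2-yl]pent-3-yn-1-yl}oxy)silane | COc1ccc(COCC#CC[C@@H](O[Si](CC)(CC)CC)[C@H]2CO2)cc1 | intermediate
7 | (5R)-5-[(2R)-oxiran-2-yl]-5-[(triethylsilyl)oxy]pent-2-yn-1-ol | OCC#CC[C@@H](O[Si](CC)(CC)CC)[C@H]1CO1 | intermediate
8 | (2Z,5R)-5-[(2R)-oxiran-2-yl]-2-(tributylstannyl)-5-[(triethylsilyl)oxy]pent-2-en-1-ol | OC/C([Sn](CCCC)(CCCC)CCCC)=C/C[C@@H](O[Si](CC)(CC)CC)[C@H]1CO1 | intermediate
9 | (2Z,5R)-2-iodo-5-[(2R)-oxiran-2-yl]-5-[(triethylsilyl)oxy]pent-2-en-1-ol | OC/C(I)=C/C[C@@H](O[Si](CC)(CC)CC)[C@H]1CO1 | intermediate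
10 | (2E,6E)-farnesol | CC(C)=CCC/C(C)=C/CC/C(C)=C/CO | starting material
11 | (2E,6E)-farnesal | CC(C)=CCC/C(C)=C/CC/C(C)=C/C=O | intermediate
12 | (3E,7E)-4,8,12-trimethyltrideca-1,3,7,11-tetraene | CC(C)=CCC/C(C)=C/CC/C(C)=C/C=C | intermediate
13 | 9-[(3E,7E)-4,8,12-trimethyltrideca-3,7,11-trien-1-yl]-9-borabicyclo[3.3.1]nonane | CC(C)=CCC/C(C)=C/CC/C(C)=C/CCB1C2CCCC1CCC2 | intermediate
14 | (2E,5E,9E)-6,10,14-trimethyl-2-{(2R)-2-[(2R)-oxiran-2-yl]-2-[(triethylsilyl)oxy]ethylidene}pentadeca-5,9,13-trien-1-ol | CC(C)=CCC/C(C)=C/CC/C(C)=C/CC/C(CO)=C\C[C@@H](O[Si](CC)(CC)CC)[C@H]1CO1 | intermediate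
15 | (2R)-2-[(1R,3E,7E,11E)-8,12,16-trimethyl-1-[(triethylsilyl)oxy]-4-{[(triethylsilyl)oxy]methyl}heptadeca-3,7,11,15-tetraen-1-yl]oxirane | CC(C)=CCC/C(C)=C/CC/C(C)=C/CC/C(CO[Si](CC)(CC)CC)=C\C[C@@H](O[Si](CC)(CC)CC)[C@H]1CO1 | intermediate
16 | (4R)-4-[(1R,3E,7E,11E)-8,12,16-trimethyl-1-[(triethylsilyl)oxy]-4-{[(triethylsilyl)oxy]methyl}heptadeca-3,7,11,15-tetraen-1-yl]oxetan-2-one | CC(C)=CCC/C(C)=C/CC/C(C)=C/CC/C(CO[Si](CC)(CC)CC)=C\C[C@@H](O[Si](CC)(CC)CC)[C@H]1CC(=O)O1 | intermediate
17 | (3S)-3-[(1R,3E,7E,11E)-8,12,16-trimethyl-1-[(triethylsilyl)oxy]-4-{[(triethylsilyl)oxy]methyl}heptadeca-3,7,11,15-tetraen-1-yl]oxolane-2,5-dione | CC(C)=CCC/C(C)=C/CC/C(C)=C/CC/C(CO[Si](CC)(CC)CC)=C\C[C@@H](O[Si](CC)(CC)CC)[C@@H]1CC(=O)OC1=O | intermediate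
18 | (3S)-3-[(1R,3E,7E,11E)-1-hydroxy-4-(hydroxymethyl)-8,12,16-trimethylheptadeca-3,7,11,15-tetraen-1-yl]oxolane-2,5-dione | CC(C)=CCC/C(C)=C/CC/C(C)=C/CC/C(CO)=C\C[C@@H](O)[C@@H]1CC(=O)OC1=O | intermediate
19 | (3S)-3-[(1R,3E,7E,11E)-4-formyl-1-hydroxy-8,12,16-trimethylheptadeca-3,7,11,15-tetraen-1-yl]oxolane-2,5-dione | CC(C)=CCC/C(C)=C/CC/C(C)=C/CC/C(C=O)=C\C[C@@H](O)[C@@H]1CC(=O)OC1=O | target

**Totals**
Total step count: 13. Longest linear sequence: 11 steps (steps 1–6 and 9–13, from 1 to 19).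

**Steps most likely to fail**

Step 11. What may go wrong: the second CO insertion stalls. SN2 attack of the cobaltate on the lactone carbon is slow because that carbon is flanked by the silyloxy-bearing carbon. Lewis-acid isomerisation of the epoxide and β-elimination of the silyloxy group could then consume material.
Fallback (sets out from 15, comes back at 17): the anhydride carbons are brought in as a succinate, and the two stereocentres are made by an auxiliary-controlled syn-aldol reaction instead of by carbonylation. 15 is hydrolysed with HClO4 (cat.) in THF/H2O, which opens the epoxide and removes both silyl ethers to give tetraol F1. NaIO4 then cleaves the 1,2,3-triol to β,γ-unsaturated hydroxy aldehyde F2, which is silylated at once (TESCl, imidazole) to silyloxy aldehyde F3. Succinyl imide F4 is obtained by N-acylation of lithiated (4S)-4-benzyl-1,3-oxazolidin-2-one with methyl 4-chloro-4-oxobutanoate. Bu2BOTf/i-Pr2NEt converts it into boron enolate F5, which should add to F3 through the chair transition state of the Evans syn-aldol reaction to give aldol adduct F6 with the (S)-α/(R)-carbinol pair of the target. Silylation (TESOTf, 2,6-lutidine) gives silyl ether F7. LiOH/H2O2 removes the auxiliary and the methyl ester to give diacid F8, and cyclodehydration with dicyclohexylcarbodiimide in CH2Cl2 closes the anhydride to give 17.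

Step 12. What may go wrong: acyl transfer once the hydroxyls are free. The primary allylic alcohol can open the anhydride of a second molecule, and the secondary alcohol can attack the distal carbonyl (ring–chain isomerisation to the γ-lactone acid). Pyridine and the longer exposure needed to remove two silyl ethers favour both.
Fallback (sets out from 14, comes back at 19): the enal is set before the ring is made, so no primary alcohol ever stands beside the anhydride and the last step removes a single silyl ether. 14 is oxidised with TEMPO/PhI(OAc)2 to epoxy enal F9. Double carbonylation under the conditions of step 11 should give, by way of lactone F10, silyloxy anhydride enal F11. Brief treatment with HF·pyridine in THF at −20 °C then gives 19.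

Step 5. What may go wrong: loss of regio- and stereocontrol in the hydrostannation, because the epoxide and silyl ether oxygens compete with the hydroxyl for the hydrogen-bond array at ruthenium; protodestannylation of the product is a further risk.
Fallback (sets out from 2, comes back at 9): the iodoalkene is made from an enal by iodination and reduction instead of from an alkyne. 2 is opened with vinylmagnesium bromide and CuI (cat.) in THF at −40 °C to homoallylic epoxy alcohol F12, which is silylated (TESCl, imidazole) to silyl ether F13. Cross-metathesis with crotonaldehyde (second-generation Grubbs catalyst, CH2Cl2, 40 °C) should give (E)-enal F14. α-Iodination with I2, K2CO3 and DMAP (cat.) in THF/H2O proceeds by addition–elimination and should give the thermodynamic geometry with iodine cis to the chain, (Z)-iodo enal F15. Luche reduction (NaBH4, CeCl3·7H2O, MeOH, −40 °C) then gives 9.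

**Further compounds**

F1 | step 11 | (2R,3R,5E,9E,13E)-6-(hydroxymethyl)-10,14,18-trimethylnonadeca-5,9,13,17-tetraene-1,2,3-triol | CC(C)=CCC/C(C)=C/CC/C(C)=C/CC/C(CO)=C\C[C@@H](O)[C@H](O)CO
F2 | step 11 | (3E,7E,11E)-4-(hydroxymethyl)-8,12,16-trimethylheptadeca-3,7,11,15-tetraenal | CC(C)=CCC/C(C)=C/CC/C(C)=C/CC/C(CO)=C\CC=O
F3 | step 11 | (3E,7E,11E)-8,12,16-trimethyl-4-{[(triethylsilyl)oxy]methyl}heptadeca-3,7,11,15-tetraenal | CC(C)=CCC/C(C)=C/CC/C(C)=C/CC/C(CO[Si](CC)(CC)CC)=C\CC=O
F4 | step 11 | methyl 4-[(4S)-4-benzyl-2-oxo-1,3-oxazolidin-3-yl]-4-oxobutanoate | COC(=O)CCC(=O)N1[C@@H](Cc2ccccc2)COC1=O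
F5 | step 11 | dibutylboron (Z)-enolate of F4 | CCCCB(CCCC)O/C(=C\CC(=O)OC)N1[C@@H](Cc2ccccc2)COC1=O
F6 | step 11 | methyl (3S,4R,6E,10E,14E)-3-{[(4S)-4-benzyl-2-oxo-1,3-oxazolidin-3-yl]carbonyl}-4-hydroxy-11,15,19-trimethyl-7-{[(triethylsilyl)oxy]methyl}icosa-6,10,14,18-tetraenoate | CC(C)=CCC/C(C)=C/CC/C(C)=C/CC/C(CO[Si](CC)(CC)CC)=C\C[C@@H](O)[C@H](CC(=O)OC)C(=O)N1[C@@H](Cc2ccccc2)COC1=O
F7 | step 11 | 4-O-triethylsilyl ether of F6 | CC(C)=CCC/C(C)=C/CC/C(C)=C/CC/C(CO[Si](CC)(CC)CC)=C\C[C@@H](O[Si](CC)(CC)CC)[C@H](CC(=O)OC)C(=O)N1[C@@H](Cc2ccccc2)COC1=O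
F8 | step 11 | (2S)-2-[(1R,3E,7E,11E)-8,12,16-trimethyl-1-[(triethylsilyl)oxy]-4-{[(triethylsilyl)oxy]methyl}heptadeca-3,7,11,15-tetraen-1-yl]butanedioic acid | CC(C)=CCC/C(C)=C/CC/C(C)=C/CC/C(CO[Si](CC)(CC)CC)=C\C[C@@H](O[Si](CC)(CC)CC)[C@H](CC(=O)O)C(=O)O
F9 | step 12 | (2E,5E,9E)-6,10,14-trimethyl-2-{(2R)-2-[(2R)-oxiran-2-yl]-2-[(triethylsilyl)oxy]ethylidene}pentadeca-5,9,13-trienal | CC(C)=CCC/C(C)=C/CC/C(C)=C/CC/C(C=O)=C\C[C@@H](O[Si](CC)(CC)CC)[C@H]1CO1
F10 | step 12 | (4R)-4-[(1R,3E,7E,11E)-4-formyl-8,12,16-trimethyl-1-[(triethylsilyl)oxy]heptadeca-3,7,11,15-tetraen-1-yl]oxetan-2-one | CC(C)=CCC/C(C)=C/CC/C(C)=C/CC/C(C=O)=C\C[C@@H](O[Si](CC)(CC)CC)[C@H]1CC(=O)O1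
F11 | step 12 | (3S)-3-[(1R,3E,7E,11E)-4-formyl-8,12,16-trimethyl-1-[(triethylsilyl)oxy]heptadeca-3,7,11,15-tetraen-1-yl]oxolane-2,5-dione | CC(C)=CCC/C(C)=C/CC/C(C)=C/CC/C(C=O)=C\C[C@@H](O[Si](CC)(CC)CC)[C@@H]1CC(=O)OC1=O
F12 | step 5 | (1R)-1-[(2R)-oxiran-2-yl]but-3-en-1-ol | C=CC[C@@H](O)[C@H]1CO1
F13 | step 5 | triethyl({(1R)-1-[(2R)-oxiran-2-yl]but-3-en-1-yl}oxy)silane | C=CC[C@@H](O[Si](CC)(CC)CC)[C@H]1CO1
F14 | step 5 | (2E,5R)-5-[(2R)-oxiran-2-yl]-5-[(triethylsilyl)oxy]pent-2-enal | O=C/C=C/C[C@@H](O[Si](CC)(CC)CC)[C@H]1CO1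
F15 | step 5 | (2Z,5R)-2-iodo-5-[(2R)-oxiran-2-yl]-5-[(triethylsilyl)oxy]pent-2-enal | O=C/C(I)=C/C[C@@H](O[Si](CC)(CC)CC)[C@H]1CO1
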